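**Retrosynthetic overview**

1. The target is a (2S)-7-hydroxyflavanone (rings A and C) whose ring B carries a fused (3''S)-3-hydroxy-2,2-dimethyldihydropyran (ring D). The last two steps are a Jacobsen epoxidation of a 2,2-dimethylchromene and one global hydrogenolysis (epoxide C4''–O bond, two benzyl ethers, one C–Cl bond).
2. Ring C is cut at two bonds at once, O1–C8a and C4–C4a. An aryne (ring A) is joined to the alkoxide oxygen and the acyl carbon of an (S)-β-hydroxy Weinreb amide, and the ring closes when the aryl anion at C4a attacks C4.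
3. Enabling feature: O1 and the C4 carbonyl sit on the adjacent ring-A carbons C8a and C4a (the two termini of an aryne) and are 1,3-related through C2–C3 (an aldol unit). A chlorine at C5 steers the aryne addition and leaves in the final hydrogenolysis.
4. The amide comes from 3-(benzyloxy)-4-hydroxybenzaldehyde: propargyl ether formation and Claisen rearrangement/electrocyclisation build the chromene, then aldol addition, oxidation and asymmetric transfer hydrogenation set C2. The aryne precursor comes from 4-(benzyloxy)phenol in three steps.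
5. Ring order: B (bought) → D as chromene (step 2) → A (bought, delivered as aryne) → C (step 9) → C3'' stereocentre (steps 10 and 11).

Key step: step 9

Remark: 3-(benzyloxy)-4-hydroxybenzaldehyde and 4-(benzyloxy)phenol are taken as catalogue compounds; flavanone locants (O1, C2, C3, C4, C4a, C5–C8, C8a) are used for rings C and A, and doubly primed locants for the dimethylpyran ring D fused to ring B.

**Route**

Step 1
Reactants: 1 3-(benzyloxy)-4-hydroxybenzaldehyde
Product: 2 3-(benzyloxy)-4-[(2-methylbut-3-yn-2-yl)oxy]benzaldehyde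
Conditions: 3-chloro-3-methylbut-1-yne, K2CO3, KI (cat.), CuI (cat.), acetone, reflux
Reagents that add atoms: 3-chloro-3-methylbut-1-yne, C#CC(C)(C)Cl
Why: O-Alkylation of the potassium phenoxide with the tertiary propargylic chloride (copper-assisted Williamson-type etherification) is the standard entry to aryl 1,1-dimethylpropargyl ethers, and the aldehyde is inert to it.

Step 2
Reactants: 2 3-(benzyloxy)-4-[(2-methylbut-3-yn-2-yl)oxy]benzaldehyde
Product: 5 8-(benzyloxy)-2,2-dimethyl-2H-chromene-6-carbaldehyde, via allenylphenol 3 (not isolated), via o-quinone methide 4 (not isolated)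
Conditions: PhNEt2, 190 °C
Reagents that add atoms: none
Why: Aromatic propargyl Claisen rearrangement to the only free ortho position gives allenylphenol 3, whose 1,5-hydrogen shift to o-quinone methide 4 and oxa-6π electrocyclisation should close the 2,2-dimethyl-2H-chromene (ring D skeleton).

Step 3
Reactants: 5 8-(benzyloxy)-2,2-dimethyl-2H-chromene-6-carbaldehyde
Product: 6 rac-3-[8-(benzyloxy)-2,2-dimethyl-2H-chromen-6-yl]-3-hydroxy-N-methoxy-N-methylpropanamide
Conditions: MeC(O)N(OMe)Me, LDA, THF, −78 °C; then 5; aq NH4Cl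
Reagents that add atoms: N-methoxy-N-methylacetamide, CC(=O)N(C)OC
Why: Aldol addition of the lithium enolate of the Weinreb acetamide to the aromatic aldehyde installs C3 and C4; the carbinol centre is formed as a racemate and is erased in step 4.

Step 4
Reactants: 6 rac-3-[8-(benzyloxy)-2,2-dimethyl-2H-chromen-6-yl]-3-hydroxy-N-methoxy-N-methylpropanamide
Product: 7 3-[8-(benzyloxy)-2,2-dimethyl-2H-chromen-6-yl]-N-methoxy-N-methyl-3-oxopropanamide
Conditions: Dess–Martin periodinane, CH2Cl2, 0 °C → rt
Reagents that add atoms: none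
Why: Dess–Martin oxidation of the benzylic secondary alcohol gives the β-keto amide under neutral conditions that leave the chromene alkene, the benzyl ether and the Weinreb amide untouched.

Step 5
Reactants: 7 3-[8-(benzyloxy)-2,2-dimethyl-2H-chromen-6-yl]-N-methoxy-N-methyl-3-oxopropanamide
Product: 8 (3S)-3-[8-(benzyloxy)-2,2-dimethyl-2H-chromen-6-yl]-3-hydroxy-N-methoxy-N-methylpropanamide
Conditions: RuCl[(S,S)-TsDPEN](p-cymene) (1 mol %), HCO2H/Et3N (5:2), CH2Cl2, 30 °C
Reagents that add atoms: none
Why: Noyori–Ikariya asymmetric transfer hydrogenation of the aryl ketone: the (S,S)-TsDPEN ligand directs hydride to the carbonyl face that gives the (S)-carbinol (same sense as for acetophenone, aryl ranking above CH2), which sets the future C2, and the catalyst does not touch the alkene or the benzyl ether.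

Step 6
Reactants: 9 4-(benzyloxy)phenol
Product: 10 4-(benzyloxy)-2-chlorophenol
Conditions: SO2Cl2, i-Bu2NH (cat.), toluene, 70 °C
Reagents that add atoms: sulfuryl chloride, O=S(=O)(Cl)Cl
Why: Amine-catalysed electrophilic chlorination with SO2Cl2 is ortho-selective for phenols and the para position is blocked, so monochlorination next to the hydroxyl group is expected.

Step 7
Reactants: 10 4-(benzyloxy)-2-chlorophenol
Product: 11 4-(benzyloxy)-2-bromo-6-chlorophenol
Conditions: NBS, i-Pr2NH (cat.), CH2Cl2, 0 °C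
Reagents that add atoms: N-bromosuccinimide, O=C1CCC(=O)N1Br
Why: Electrophilic bromination with NBS under the same amine catalysis takes the remaining position ortho to the hydroxyl group.

Step 8
Reactants: 11 4-(benzyloxy)-2-bromo-6-chlorophenol
Product: 14 4-(benzyloxy)-2-chloro-6-(trimethylsilyl)phenyl trifluoromethanesulfonate, via aryl silyl ether 12 (not isolated), via lithium silylphenolate 13 (not isolated)
Conditions: HMDS, THF, 65 °C, then evaporate; n-BuLi, THF, −100 → −78 °C; Tf2O, −78 °C → rt
Reagents that add atoms: hexamethyldisilazane, C[Si](C)(C)N[Si](C)(C)C; trifluoromethanesulfonic anhydride, O=S(=O)(OS(=O)(=O)C(F)(F)F)C(F)(F)F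
Why: Standard one-flask route to a Kobayashi aryne precursor: O-silylation, bromine–lithium exchange (faster than any reaction at chlorine or at the benzyl ether at −100 °C) with retro-Brook 1,3 O-to-C silyl migration, and triflation of the resulting phenolate.

Step 9
Reactants: 8 (3S)-3-[8-(benzyloxy)-2,2-dimethyl-2H-chromen-6-yl]-3-hydroxy-N-methoxy-N-methylpropanamide; 14 4-(benzyloxy)-2-chloro-6-(trimethylsilyl)phenyl trifluoromethanesulfonate
Product: 19 (2S)-7-(benzyloxy)-2-[8-(benzyloxy)-2,2-dimethyl-2H-chromen-6-yl]-5-chloro-2,3-dihydro-4H-chromen-4-one, via sodium alkoxide 15 (not isolated), via chloroaryne 16 (not isolated), via aryl anion 17 (not isolated), via tetrahedral adduct 18 (not isolated)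
Conditions: NaH, THF, 0 °C; then 14 (1.3 equiv), CsF, 18-crown-6, THF, −20 °C → rt; cold aq NH4Cl
Reagents that add atoms: none
Why: Proposed new method: CsF releases chloroaryne 16 from 14 and the alkoxide oxygen of 15 adds to the aryne carbon remote from chlorine (the future C8a), because the C–Cl bond distorts the aryne and stabilises negative charge on the neighbouring carbon, so that aryl anion 17 carries its charge at the future C4a. This anion adds to the Weinreb carbonyl (C4) in a 6-exo-trig acyl addition that forms the C4–C4a bond and closes ring C as the tetrahedral adduct 18, which gives the ketone only on the buffered quench. The closest known reaction types are the aryne annulation of salicylate esters to xanthones (tandem O-arylation and intramolecular acylation) and the Parham cyclisation of o-lithioaryl ethers onto Weinreb amides; what is new is an aliphatic secondary alkoxide as the oxygen partner. No stereocentre is formed: C2 keeps its (S) configuration because the C2–O1 bond is never broken and because the ketone, which base could open by retro-oxa-Michael reaction, stays masked in 18 while base is present. The step needs regioselective aryne addition, secured by the C5 chlorine and the bulk of the alkoxide, and acylation faster than proton transfer from C3–H or chloride loss from 17, secured by the six-membered geometry, the non-enolised Weinreb amide and the low temperature.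

Step 10
Reactants: 19 (2S)-7-(benzyloxy)-2-[8-(benzyloxy)-2,2-dimethyl-2H-chromen-6-yl]-5-chloro-2,3-dihydro-4H-chromen-4-one
Product: 20 (2S)-7-(benzyloxy)-2-[(1aS,7bS)-4-(benzyloxy)-2,2-dimethyl-1a,7b-dihydro-2H-oxireno[2,3-c]chromen-6-yl]-5-chloro-2,3-dihydro-4H-chromen-4-one
Conditions: (S,S)-(salen)MnCl [(S,S)-N,N'-bis(3,5-di-tert-butylsalicylidene)-1,2-cyclohexanediamine manganese chloride] (5 mol %), mCPBA, NMO, CH2Cl2, −78 °C
Reagents that add atoms: 3-chloroperbenzoic acid, OOC(=O)c1cccc(Cl)c1
Why: Jacobsen–Katsuki epoxidation of the cis-disubstituted, aryl-conjugated chromene alkene under the anhydrous low-temperature protocol: the (S,S)-salen ligand controls the face and should give the (1aS,7bS) epoxide (3''S,4''S) independently of the remote C2 centre, and the absence of aqueous base protects C2.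

Step 11
Reactants: 20 (2S)-7-(benzyloxy)-2-[(1aS,7bS)-4-(benzyloxy)-2,2-dimethyl-1a,7b-dihydro-2H-oxireno[2,3-c]chromen-6-yl]-5-chloro-2,3-dihydro-4H-chromen-4-one
Product: 21 (2S)-2-[(3S)-3,8-dihydroxy-2,2-dimethyl-3,4-dihydro-2H-chromen-6-yl]-7-hydroxy-2,3-dihydro-4H-chromen-4-one
Conditions: H2 (1 atm), 10% Pd/C, NaOAc, EtOAc/EtOH, rt
Reagents that add atoms: none
Why: Heterogeneous hydrogenolysis over Pd should cleave the benzylic C4''–O bond of the epoxide (the C3''–O bond and its configuration are untouched, giving the (3''S)-alcohol), both benzyl ethers and the aryl C–Cl bond in one operation, with NaOAc taking up the HCl without opening ring C.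

**Compound list**

1 | 3-(benzyloxy)-4-hydroxybenzaldehyde | O=Cc1ccc(O)c(OCc2ccccc2)c1 | starting material
2 | 3-(benzyloxy)-4-[(2-methylbut-3-yn-2-yl)oxy]benzaldehyde | O=Cc1ccc(OC(C)(C)C#C)c(OCc2ccccc2)c1 | intermediate
3 | 3-(benzyloxy)-4-hydroxy-5-(3-methylbuta-1,2-dien-1-yl)benzaldehyde (allenylphenol, not isolated) | O=Cc1cc(C=C=C(C)C)c(O)c(OCc2ccccc2)c1 | intermediate
4 | 5-(benzyloxy)-3-(3-methylbut-2-en-1-ylidene)-4-oxocyclohexa-1,5-diene-1-carbaldehyde (o-quinone methide, not isolated) | O=CC1=CC(=CC=C(C)C)C(=O)C(OCc2ccccc2)=C1 | intermediate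
5 | 8-(benzyloxy)-2,2-dimethyl-2H-chromene-6-carbaldehyde | CC1(C)C=Cc2cc(C=O)cc(OCc3ccccc3)c2O1 | intermediate
6 | rac-3-[8-(benzyloxy)-2,2-dimethyl-2H-chromen-6-yl]-3-hydroxy-N-methoxy-N-methylpropanamide (racemate) | CON(C)C(=O)CC(O)c1cc2C=CC(C)(C)Oc2c(OCc2ccccc2)c1 | intermediate
7 | 3-[8-(benzyloxy)-2,2-dimethyl-2H-chromen-6-yl]-N-methoxy-N-methyl-3-oxopropanamide | CON(C)C(=O)CC(=O)c1cc2C=CC(C)(C)Oc2c(OCc2ccccc2)c1 | intermediate
8 | (3S)-3-[8-(benzyloxy)-2,2-dimethyl-2H-chromen-6-yl]-3-hydroxy-N-methoxy-N-methylpropanamide | CON(C)C(=O)C[C@H](O)c1cc2C=CC(C)(C)Oc2c(OCc2ccccc2)c1 | intermediate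
9 | 4-(benzyloxy)phenol | Oc1ccc(OCc2ccccc2)cc1 | starting material
10 | 4-(benzyloxy)-2-chlorophenol | Oc1ccc(OCc2ccccc2)cc1Cl | intermediate
11 | 4-(benzyloxy)-2-bromo-6-chlorophenol | Oc1c(Br)cc(OCc2ccccc2)cc1Cl | intermediate
12 | [4-(benzyloxy)-2-bromo-6-chlorophenoxy]trimethylsilane (not isolated) | C[Si](C)(C)Oc1c(Br)cc(OCc2ccccc2)cc1Cl | intermediate
13 | lithium 4-(benzyloxy)-2-chloro-6-(trimethylsilyl)phenolate (not isolated) | C[Si](C)(C)c1cc(OCc2ccccc2)cc(Cl)c1[O-].[Li+] | intermediate
14 | 4-(benzyloxy)-2-chloro-6-(trimethylsilyl)phenyl trifluoromethanesulfonate | C[Si](C)(C)c1cc(OCc2ccccc2)cc(Cl)c1OS(=O)(=O)C(F)(F)F | intermediate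
15 | sodium (1S)-1-[8-(benzyloxy)-2,2-dimethyl-2H-chromen-6-yl]-3-[methoxy(methyl)amino]-3-oxopropan-1-olate (not isolated) | CON(C)C(=O)C[C@H]([O-])c1cc2C=CC(C)(C)Oc2c(OCc2ccccc2)c1.[Na+] | intermediate
16 | 5-(benzyloxy)-3-chlorobenzyne (5-(benzyloxy)-3-chloro-1,2-didehydrobenzene, not isolated) | ClC1=CC(OCc2ccccc2)=CC#C1 | intermediate
17 | sodium 4-(benzyloxy)-2-{(1S)-1-[8-(benzyloxy)-2,2-dimethyl-2H-chromen-6-yl]-3-[methoxy(methyl)amino]-3-oxopropoxy}-6-chlorobenzen-1-ide (aryl anion, not isolated) | CON(C)C(=O)C[C@H](Oc1cc(OCc2ccccc2)cc(Cl)[c-]1)c1cc2C=CC(C)(C)Oc2c(OCc2ccccc2)c1.[Na+] | intermediate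
18 | sodium (2S)-7-(benzyloxy)-2-[8-(benzyloxy)-2,2-dimethyl-2H-chromen-6-yl]-5-chloro-4-[methoxy(methyl)amino]-3,4-dihydro-2H-chromen-4-olate (C4 epimers, not isolated) | CON(C)C1([O-])C[C@H](Oc2cc(OCc3ccccc3)cc(Cl)c12)c1cc2C=CC(C)(C)Oc2c(OCc2ccccc2)c1.[Na+] | intermediate
19 | (2S)-7-(benzyloxy)-2-[8-(benzyloxy)-2,2-dimethyl-2H-chromen-6-yl]-5-chloro-2,3-dihydro-4H-chromen-4-one | CC1(C)C=Cc2cc(cc(OCc3ccccc3)c2O1)[C@@H]1CC(=O)c2c(Cl)cc(OCc3ccccc3)cc2O1 | intermediate
20 | (2S)-7-(benzyloxy)-2-[(1aS,7bS)-4-(benzyloxy)-2,2-dimethyl-1a,7b-dihydro-2H-oxireno[2,3-c]chromen-6-yl]-5-chloro-2,3-dihydro-4H-chromen-4-one | CC1(C)Oc2c(OCc3ccccc3)cc(cc2[C@@H]2O[C@H]12)[C@@H]1CC(=O)c2c(Cl)cc(OCc3ccccc3)cc2O1 | intermediate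
21 | (2S)-2-[(3S)-3,8-dihydroxy-2,2-dimethyl-3,4-dihydro-2H-chromen-6-yl]-7-hydroxy-2,3-dihydro-4H-chromen-4-one | CC1(C)Oc2c(O)cc([C@@H]3CC(=O)c4ccc(O)cc4O3)cc2C[C@@H]1O | target

**Step count and risks**

Total step count: 11. Longest linear sequence: 8 steps (1, 2, 3, 4, 5, 9, 10, 11); the aryne precursor branch (6, 7, 8) joins at step 9.

Steps most likely to fail:

1. Step 9 (Proposed new method). What may go wrong: proton transfer from C3–H to the aryl anion followed by β-elimination of the aryloxide; retro-aldol fragmentation of the alkoxide before it meets the aryne; loss of regiocontrol in the aryne addition; premature collapse of the tetrahedral adduct, which would expose the ketone to base and erode C2.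
Fallback (known chemistry; sets out from 8, returns at 21): the two ring-C bonds are made one after the other. 4-Bromo-3-iodophenol is benzylated (BnBr, K2CO3, DMF) to 4-(benzyloxy)-1-bromo-2-iodobenzene F1. Ullmann-type etherification of 8 with F1 at the C–I bond (CuI, 3,4,7,8-tetramethyl-1,10-phenanthroline, Cs2CO3, toluene, 90 °C) leaves the carbinol C–O bond untouched, so C2 is retained, and gives (3S)-3-[5-(benzyloxy)-2-bromophenoxy]-3-[8-(benzyloxy)-2,2-dimethyl-2H-chromen-6-yl]-N-methoxy-N-methylpropanamide F2. Bromine–lithium exchange and Parham cyclisation onto the Weinreb amide (t-BuLi, THF, −100 °C, then aq NH4Cl) close ring C through the same C4–C4a bond and give the chlorine-free flavanone (2S)-7-(benzyloxy)-2-[8-(benzyloxy)-2,2-dimethyl-2H-chromen-6-yl]-2,3-dihydro-4H-chromen-4-one F3. Epoxidation as in step 10 gives (2S)-7-(benzyloxy)-2-[(1aS,7bS)-4-(benzyloxy)-2,2-dimethyl-1a,7b-dihydro-2H-oxireno[2,3-c]chromen-6-yl]-2,3-dihydro-4H-chromen-4-one F4, and hydrogenolysis as in step 11 (NaOAc not needed) gives 21.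

2. Step 11. What may go wrong: over-reduction while the C–Cl cleavage is being forced (hydrogenolysis of the benzylic C2–O1 bond or reduction of the C4 carbonyl), or solvolysis of the electron-rich epoxide before it is hydrogenolysed.
Fallback (sets out from 20, returns at 21): the four reductions are split into two operations of different mechanism. Hydrogenolysis without base (H2, Pd/C, EtOAc, rt) is stopped as soon as the epoxide and both benzyl ethers have reacted, which should leave the aryl chloride in place and give (2S)-5-chloro-2-[(3S)-3,8-dihydroxy-2,2-dimethyl-3,4-dihydro-2H-chromen-6-yl]-7-hydroxy-2,3-dihydro-4H-chromen-4-one F6. The C–Cl bond, activated for oxidative addition by the ortho carbonyl group, is then reduced by homogeneous formate transfer (Pd(OAc)2, XPhos, HCO2NH4, DMF, 50 °C), a process that cannot hydrogenolyse benzylic C–O bonds, to give 21.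

3. Step 10. What may go wrong: incomplete facial control on the elaborate substrate, oxidative or base-mediated erosion of C2 next to the flavanone carbonyl, or ionisation of the electron-rich benzylic epoxide during isolation.
Fallback (sets out from 8, returns at 20): the order of oxidation and annulation is exchanged so that no flavanone is present during the epoxidation. Alcohol 8 is epoxidised under the conditions of step 10 (catalyst control as before; the free carbinol should be tolerated at −78 °C) to (3S)-3-[(1aS,7bS)-4-(benzyloxy)-2,2-dimethyl-1a,7b-dihydro-2H-oxireno[2,3-c]chromen-6-yl]-3-hydroxy-N-methoxy-N-methylpropanamide F5. Its sodium alkoxide is then annulated with 14 exactly as in step 9 (the epoxide should be inert to alkoxide and fluoride at or below room temperature), which gives 20 directly.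

Further compounds
F1 | step 9 | 4-(benzyloxy)-1-bromo-2-iodobenzene | Brc1ccc(OCc2ccccc2)cc1I
F2 | step 9 | (3S)-3-[5-(benzyloxy)-2-bromophenoxy]-3-[8-(benzyloxy)-2,2-dimethyl-2H-chromen-6-yl]-N-methoxy-N-methylpropanamide | CON(C)C(=O)C[C@H](Oc1cc(OCc2ccccc2)ccc1Br)c1cc2C=CC(C)(C)Oc2c(OCc2ccccc2)c1
F3 | step 9 | (2S)-7-(benzyloxy)-2-[8-(benzyloxy)-2,2-dimethyl-2H-chromen-6-yl]-2,3-dihydro-4H-chromen-4-one | CC1(C)C=Cc2cc(cc(OCc3ccccc3)c2O1)[C@@H]1CC(=O)c2ccc(OCc3ccccc3)cc2O1
F4 | step 9 | (2S)-7-(benzyloxy)-2-[(1aS,7bS)-4-(benzyloxy)-2,2-dimethyl-1a,7b-dihydro-2H-oxireno[2,3-c]chromen-6-yl]-2,3-dihydro-4H-chromen-4-one | CC1(C)Oc2c(OCc3ccccc3)cc(cc2[C@@H]2O[C@H]12)[C@@H]1CC(=O)c2ccc(OCc3ccccc3)cc2O1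
F5 | step 10 | (3S)-3-[(1aS,7bS)-4-(benzyloxy)-2,2-dimethyl-1a,7b-dihydro-2H-oxireno[2,3-c]chromen-6-yl]-3-hydroxy-N-methoxy-N-methylpropanamide | CC1(C)Oc2c(OCc3ccccc3)cc(cc2[C@@H]2O[C@H]12)[C@@H](O)CC(=O)N(C)OC
F6 | step 11 | (2S)-5-chloro-2-[(3S)-3,8-dihydroxy-2,2-dimethyl-3,4-dihydro-2H-chromen-6-yl]-7-hydroxy-2,3-dihydro-4H-chromen-4-one | CC1(C)Oc2c(O)cc([C@@H]3CC(=O)c4c(Cl)cc(O)cc4O3)cc2C[C@@H]1O
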